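The route rests on closing ring A last. Its two quaternary carbons, C4 and C10, are 1,3-related through C5 and otherwise joined only by the bare trimethylene C1–C2–C3; with C18 as an ester and C9 as a ketone both are enolate carbons. In one flask 1-chloro-3-iodopropane is therefore joined first to the ketone enolate carbon C10 and then to the ester enolate carbon C4, a [3+3] annulation that closes ring A and relays both quaternary centres from the single C5 stereocentre of a ring B keto ester. That centre comes from a CBS reduction and a Johnson–Claisen rearrangement; an alkoxymethylene group blocks C8 and later becomes C17.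

Key step: step 5

Remark: atoms are named in labdane numbering (ring A = C1–C5, C10; ring B = C5–C10; C17 exocyclic methylene carbon; C18 the oxygen-bearing carbon on C4; C19 and C20 the methyls on C4 and C10; C11–C16 side chain). In the target the CH2O group on C4 is trans to the C10 methyl and the configuration is 4S,5S,9R,10S,13S.

Step 1
Reactants: 1 2-methylcyclohex-2-en-1-one
Product: 2 (1R)-2-methylcyclohex-2-en-1-ol
Conditions: (S)-2-methyl-CBS-oxazaborolidine (10 mol %), BH3·SMe2, THF, −20 °C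
Reagents that add atoms: none
Why: Corey–Bakshi–Shibata reduction, in which the oxazaborolidine–borane complex treats the 2-methylvinyl side as the large group and delivers hydride to one carbonyl face only, setting the (R)-carbinol that later becomes the C5 stereocentre.

Step 2
Reactants: 2 (1R)-2-methylcyclohex-2-en-1-ol; 3 1,1,1-triethoxypropane
Product: 5 ethyl 2-[(1R)-2-methylcyclohex-2-en-1-yl]propanoate (both epimers at the propanoate α-carbon), via ketene acetal 4 (not isolated)
Conditions: 3 (6 equiv), EtCO2H (cat.), 140 °C, EtOH distilled off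
Reagents that add atoms: 3 1,1,1-triethoxypropane, CCC(OCC)(OCC)OCC
Why: Johnson–Claisen rearrangement, in which the ketene acetal rearranges suprafacially so that the C–O chirality is transferred to the new C4–C5 bond and the alkene moves to C9=C10; the α-carbon configuration is irrelevant because it is enolised in step 5.

Step 3
Reactants: 5 ethyl 2-[(1R)-2-methylcyclohex-2-en-1-yl]propanoate
Product: 7 ethyl 2-[(1S)-2-methyl-3-oxocyclohexyl]propanoate (epimers at ring C2 and the α-carbon), via alkylborane 6 (not isolated)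
Conditions: BH3·THF, THF, 0 °C to rt; then Na2Cr2O7, H2SO4, H2O, Et2O, 0 °C to rt
Reagents that add atoms: chromic acid (from Na2Cr2O7 and H2SO4), O[Cr](=O)(=O)O
Why: Anti-Markovnikov hydroboration of the trisubstituted alkene puts boron on C9 and chromic acid oxidation of the C–B bond in the same flask should give the C9 ketone, the ester being inert to both reagents.

Step 4
Reactants: 7 ethyl 2-[(1S)-2-methyl-3-oxocyclohexyl]propanoate; 8 ethyl formate; 9 2-iodopropane
Product: 11 ethyl 2-[(1S,4E)-2-methyl-3-oxo-4-[(propan-2-yloxy)methylidene]cyclohexyl]propanoate, via hydroxymethylene ketone 10 (not isolated)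
Conditions: NaH, HCO2Et, EtOH (cat.), THF, 0 °C to rt; then i-PrI, DMF, 50 °C
Reagents that add atoms: 8 ethyl formate, CCOC=O; 9 2-iodopropane, CC(C)I
Why: Claisen formylation can only persist at the α-methylene C8 and O-alkylation of the resulting β-keto aldehyde enolate by the secondary iodide should give the alkoxymethylene ketone, which blocks C8 and carries the future C17.

Step 5
Reactants: 11 ethyl 2-[(1S,4E)-2-methyl-3-oxo-4-[(propan-2-yloxy)methylidene]cyclohexyl]propanoate; 12 1-chloro-3-iodopropane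
Product: 14 ethyl (1S,4aR,6E,8aS)-1,4a-dimethyl-5-oxo-6-[(propan-2-yloxy)methylidene]decahydronaphthalene-1-carboxylate (trans-fused; ester trans to the C10 methyl), via chloropropyl ketone 13 (not isolated)
Conditions: LiN(i-Pr)2 (1.05 equiv), THF, −78 to 0 °C; 12 (1.1 equiv), HMPA, −40 to 0 °C; then LiN(i-Pr)2 (1.3 equiv), −78 °C to rt
Reagents that add atoms: 12 1-chloro-3-iodopropane, ClCCCI
Why: Two successive enolate SN2 alkylations by the two ends of one trimethylene dihalide amount to a [3+3] annulation, the known double-alkylation ring synthesis with 1,3-dihalides applied to a keto ester. The first equivalent of base removes the only ketone-type α-hydrogen (C10–H; C8 is blocked and this hydrogen is more acidic than the ester α-hydrogen), and the cross-conjugated enolate attacks the iodide end to form C1–C10. A(1,2) strain with the C10 methyl holds the C5 side chain pseudo-axial, so the electrophile should enter anti to it and C1 ends trans to C4, which fixes the trans ring fusion. The second equivalent of base then forms the ester enolate, which closes ring A by 6-exo-tet displacement of chloride (C3–C4) through a chair. A(1,3) strain keeps C5–H in the plane of the exocyclic enolate, so the ester carbon should become equatorial and the C4 methyl axial, cis to the C10 methyl. The step needs C-alkylation at C10 before the ester enolate exists and iodide to react before chloride, which the acidity order and the leaving-group order should secure.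

Step 6
Reactants: 15 (3S)-3,7-dimethyloct-6-en-1-ol ((S)-citronellol); 16 tert-butyl(chloro)dimethylsilane
Product: 17 tert-butyl{[(3S)-3,7-dimethyloct-6-en-1-yl]oxy}dimethylsilane
Conditions: imidazole, CH2Cl2, rt
Reagents that add atoms: 16 tert-butyl(chloro)dimethylsilane, CC(C)(C)[Si](C)(C)Cl
Why: Standard silylation of the primary alcohol, which protects the future C15 oxygen.

Step 7
Reactants: 17 tert-butyl{[(3S)-3,7-dimethyloct-6-en-1-yl]oxy}dimethylsilane
Product: 18 (4S)-6-{[tert-butyl(dimethyl)silyl]oxy}-4-methylhexanoic acid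
Conditions: RuCl3 (cat.), NaIO4, MeCN/EtOAc/H2O, rt
Reagents that add atoms: sodium periodate, [Na+].[O-]I(=O)(=O)=O; water, O
Why: RuO4 formed in situ cleaves the trisubstituted alkene to the carboxylic acid and acetone without touching the stereocentre.

Step 8
Reactants: 18 (4S)-6-{[tert-butyl(dimethyl)silyl]oxy}-4-methylhexanoic acid
Product: 19 tert-butyl{[(3R)-5-iodo-3-methylpentyl]oxy}dimethylsilane
Conditions: PhI(OAc)2, I2, cyclohexane, hν (tungsten lamp), reflux
Reagents that add atoms: iodine, II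
Why: Radical iododecarboxylation (Hunsdiecker type, homolysis of the acyl hypoiodite) removes the carboxyl carbon and leaves the primary iodide of the five-carbon side chain; the descriptor changes only because the priorities change.

Step 9
Reactants: 14 ethyl (1S,4aR,6E,8aS)-1,4a-dimethyl-5-oxo-6-[(propan-2-yloxy)methylidene]decahydronaphthalene-1-carboxylate; 19 tert-butyl{[(3R)-5-iodo-3-methylpentyl]oxy}dimethylsilane
Product: 22 ethyl (1S,4aR,8aS)-5-[(3S)-5-{[tert-butyl(dimethyl)silyl]oxy}-3-methylpentyl]-6-formyl-1,4a-dimethyl-1,2,3,4,4a,7,8,8a-octahydronaphthalene-1-carboxylate, via organolithium 20 (not isolated), via carbinol 21 (not isolated)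
Conditions: 19, t-BuLi, Et2O, −78 °C; CeCl3, THF, −78 °C; 14, −78 to 0 °C; then 0.5 M HCl, THF, 0 °C
Reagents that add atoms: 19 tert-butyl{[(3R)-5-iodo-3-methylpentyl]oxy}dimethylsilane, ICC[C@H](C)CCO[Si](C)(C)C(C)(C)C
Why: Iodine–lithium exchange, transmetalation to the organocerium and 1,2-addition to the vinylogous ester carbonyl, then acid ionisation of the tertiary allylic carbinol and hydrolysis of the enol ether (Stork–Danheiser-type alkylative transposition) should give the tetrasubstituted enal with the side chain on C9.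

Step 10
Reactants: 22 ethyl (1S,4aR,8aS)-5-[(3S)-5-{[tert-butyl(dimethyl)silyl]oxy}-3-methylpentyl]-6-formyl-1,4a-dimethyl-1,2,3,4,4a,7,8,8a-octahydronaphthalene-1-carboxylate
Product: 23 [(1S,4aR,8aS)-5-[(3S)-5-{[tert-butyl(dimethyl)silyl]oxy}-3-methylpentyl]-6-(hydroxymethyl)-1,4a-dimethyl-1,2,3,4,4a,7,8,8a-octahydronaphthalen-1-yl]methanol
Conditions: i-Bu2AlH (6 equiv), CH2Cl2, −78 to 0 °C; aq. KNaC4H4O6
Reagents that add atoms: none
Why: i-Bu2AlH reduces the enal 1,2 and the hindered ester to the two primary alcohols (C17–OH and C18–OH), the silyl ether being inert.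

Step 11
Reactants: 23 [(1S,4aR,8aS)-5-[(3S)-5-{[tert-butyl(dimethyl)silyl]oxy}-3-methylpentyl]-6-(hydroxymethyl)-1,4a-dimethyl-1,2,3,4,4a,7,8,8a-octahydronaphthalen-1-yl]methanol; 24 2-nitrobenzenesulfonohydrazide
Product: 27 [(1S,4aS,5R,8aS)-5-[(3S)-5-{[tert-butyl(dimethyl)silyl]oxy}-3-methylpentyl]-1,4a-dimethyl-6-methylidenedecahydronaphthalen-1-yl]methanol, via sulfonylhydrazine 25 (not isolated), via allylic diazene 26 (not isolated)
Conditions: PPh3, DEAD, 24, THF, −30 °C; then rt
Reagents that add atoms: none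
Why: Mitsunobu substitution should occur only at the allylic primary alcohol (the neopentyl C18 alcohol cannot be displaced), and after loss of sulfinate the allylic diazene expels N2 in a retro-ene step that moves the alkene to C8=C17 and delivers hydrogen to C9 from the face opposite the axial C10 methyl, leaving the side chain equatorial.

Step 12
Reactants: 27 [(1S,4aS,5R,8aS)-5-[(3S)-5-{[tert-butyl(dimethyl)silyl]oxy}-3-methylpentyl]-1,4a-dimethyl-6-methylidenedecahydronaphthalen-1-yl]methanol; 28 (2E)-3-[4-(acetyloxy)phenyl]prop-2-enoic acid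
Product: 30 [(1S,4aS,5R,8aS)-5-[(3S)-5-{[tert-butyl(dimethyl)silyl]oxy}-3-methylpentyl]-1,4a-dimethyl-6-methylidenedecahydronaphthalen-1-yl]methyl (2E)-3-[4-(acetyloxy)phenyl]prop-2-enoate, via acid chloride 29 (not isolated)
Conditions: 28, (COCl)2, DMF (cat.), CH2Cl2, 0 °C to rt, evaporate; then 27, pyridine, DMAP, CH2Cl2, 0 °C to rt
Reagents that add atoms: 28 (2E)-3-[4-(acetyloxy)phenyl]prop-2-enoic acid, CC(=O)Oc1ccc(/C=C/C(=O)O)cc1
Why: DMAP-catalysed acylation of the neopentyl primary alcohol by the acid chloride, with the phenol masked as its acetate.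

Step 13
Reactants: 30 [(1S,4aS,5R,8aS)-5-[(3S)-5-{[tert-butyl(dimethyl)silyl]oxy}-3-methylpentyl]-1,4a-dimethyl-6-methylidenedecahydronaphthalen-1-yl]methyl (2E)-3-[4-(acetyloxy)phenyl]prop-2-enoate
Product: 32 (3S)-5-[(1R,4aS,5S,8aS)-5-({[(2E)-3-(4-acetyloxyphenyl)prop-2-enoyl]oxy}methyl)-5,8a-dimethyl-2-methylidenedecahydronaphthalen-1-yl]-3-methylpentanoic acid, via primary alcohol 31 (not isolated)
Conditions: CrO3, H2SO4, H2O, acetone, 0 °C
Reagents that add atoms: water, O
Why: Jones oxidation, in which aqueous acid removes the primary silyl ether and chromic acid oxidises the freed alcohol through the aldehyde hydrate to the acid, conditions that 8(17)-ene labdanes, cinnamates and aryl acetates tolerate.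

Step 14
Reactants: 32 (3S)-5-[(1R,4aS,5S,8aS)-5-({[(2E)-3-(4-acetyloxyphenyl)prop-2-enoyl]oxy}methyl)-5,8a-dimethyl-2-methylidenedecahydronaphthalen-1-yl]-3-methylpentanoic acid
Product: 33 (3S)-5-[(1R,4aS,5S,8aS)-5-({[(2E)-3-(4-hydroxyphenyl)prop-2-enoyl]oxy}methyl)-5,8a-dimethyl-2-methylidenedecahydronaphthalen-1-yl]-3-methylpentanoic acid (CNP0389065.1)
Conditions: pyrrolidine (3 equiv), CH2Cl2, 0 °C to rt; dilute HCl wash
Reagents that add atoms: none
Why: Aminolysis of the activated aryl acetate by pyrrolidine is much faster than attack on the hindered neopentyl cinnamate, so only the phenol should be unmasked.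

Compound list
1 | 2-methylcyclohex-2-en-1-one | CC1=CCCCC1=O | starting material
2 | (1R)-2-methylcyclohex-2-en-1-ol | CC1=CCCC[C@H]1O | intermediate
3 | 1,1,1-triethoxypropane (triethyl orthopropionate) | CCC(OCC)(OCC)OCC | starting material
4 | (6R)-6-[(1-ethoxyprop-1-en-1-yl)oxy]-1-methylcyclohex-1-ene (ketene acetal) | CC=C(OCC)O[C@@H]1CCCC=C1C | intermediate
5 | ethyl 2-[(1R)-2-methylcyclohex-2-en-1-yl]propanoate | CCOC(=O)C(C)[C@H]1CCCC=C1C | intermediate
6 | ethyl 2-[(1S)-3-boranyl-2-methylcyclohexyl]propanoate (alkylborane, ring C2 and C3 not defined) | CCOC(=O)C(C)[C@H]1CCCC(B)C1C | intermediate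
7 | ethyl 2-[(1S)-2-methyl-3-oxocyclohexyl]propanoate | CCOC(=O)C(C)[C@H]1CCCC(=O)C1C | intermediate
8 | ethyl formate | CCOC=O | starting material
9 | 2-iodopropane | CC(C)I | starting material
10 | ethyl 2-[(1S)-4-(hydroxymethylidene)-2-methyl-3-oxocyclohexyl]propanoate | OC=C1CC[C@H](C(C)C(=O)OCC)C(C)C1=O | intermediate
11 | ethyl 2-[(1S,4E)-2-methyl-3-oxo-4-[(propan-2-yloxy)methylidene]cyclohexyl]propanoate | CC(C)O/C=C1\CC[C@H](C(C)C(=O)OCC)C(C)C1=O | intermediate
12 | 1-chloro-3-iodopropane | ClCCCI | starting material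
13 | ethyl 2-[(1R,2R,4E)-2-(3-chloropropyl)-2-methyl-3-oxo-4-[(propan-2-yloxy)methylidene]cyclohexyl]propanoate | CC(C)O/C=C1\CC[C@H](C(C)C(=O)OCC)[C@@](C)(CCCCl)C1=O | intermediate
14 | ethyl (1S,4aR,6E,8aS)-1,4a-dimethyl-5-oxo-6-[(propan-2-yloxy)methylidene]decahydronaphthalene-1-carboxylate | CC(C)O/C=C1\CC[C@@H]2[C@@](C)(C(=O)OCC)CCC[C@@]2(C)C1=O | intermediate
15 | (3S)-3,7-dimethyloct-6-en-1-ol ((S)-citronellol) | CC(C)=CCC[C@H](C)CCO | starting material
16 | tert-butyl(chloro)dimethylsilane | CC(C)(C)[Si](C)(C)Cl | starting material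
17 | tert-butyl{[(3S)-3,7-dimethyloct-6-en-1-yl]oxy}dimethylsilane | CC(C)=CCC[C@H](C)CCO[Si](C)(C)C(C)(C)C | intermediate
18 | (4S)-6-{[tert-butyl(dimethyl)silyl]oxy}-4-methylhexanoic acid | OC(=O)CC[C@H](C)CCO[Si](C)(C)C(C)(C)C | intermediate
19 | tert-butyl{[(3R)-5-iodo-3-methylpentyl]oxy}dimethylsilane | ICC[C@H](C)CCO[Si](C)(C)C(C)(C)C | intermediate
20 | [(3S)-5-{[tert-butyl(dimethyl)silyl]oxy}-3-methylpentyl]lithium | [Li]CC[C@H](C)CCO[Si](C)(C)C(C)(C)C | intermediate
21 | ethyl (1S,4aR,6E,8aS)-5-[(3S)-5-{[tert-butyl(dimethyl)silyl]oxy}-3-methylpentyl]-5-hydroxy-1,4a-dimethyl-6-[(propan-2-yloxy)methylidene]decahydronaphthalene-1-carboxylate (carbinol carbon not defined) | CC(C)O/C=C1\CC[C@@H]2[C@@](C)(C(=O)OCC)CCC[C@@]2(C)C1(O)CC[C@H](C)CCO[Si](C)(C)C(C)(C)C | intermediate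
22 | ethyl (1S,4aR,8aS)-5-[(3S)-5-{[tert-butyl(dimethyl)silyl]oxy}-3-methylpentyl]-6-formyl-1,4a-dimethyl-1,2,3,4,4a,7,8,8a-octahydronaphthalene-1-carboxylate | O=CC=1CC[C@@H]2[C@@](C)(C(=O)OCC)CCC[C@@]2(C)C1CC[C@H](C)CCO[Si](C)(C)C(C)(C)C | intermediate
23 | [(1S,4aR,8aS)-5-[(3S)-5-{[tert-butyl(dimethyl)silyl]oxy}-3-methylpentyl]-6-(hydroxymethyl)-1,4a-dimethyl-1,2,3,4,4a,7,8,8a-octahydronaphthalen-1-yl]methanol | OCC=1CC[C@@H]2[C@@](C)(CO)CCC[C@@]2(C)C1CC[C@H](C)CCO[Si](C)(C)C(C)(C)C | intermediate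
24 | 2-nitrobenzenesulfonohydrazide | NNS(=O)(=O)c1ccccc1[N+](=O)[O-] | starting material
25 | N-(2-nitrobenzenesulfonyl)-N-alkylhydrazine formed from 23 at C17 | NN(CC=1CC[C@@H]2[C@@](C)(CO)CCC[C@@]2(C)C1CC[C@H](C)CCO[Si](C)(C)C(C)(C)C)S(=O)(=O)c3ccccc3[N+](=O)[O-] | intermediate
26 | allylic diazene (C17–N=NH) | N=NCC=1CC[C@@H]2[C@@](C)(CO)CCC[C@@]2(C)C1CC[C@H](C)CCO[Si](C)(C)C(C)(C)C | intermediate
27 | [(1S,4aS,5R,8aS)-5-[(3S)-5-{[tert-butyl(dimethyl)silyl]oxy}-3-methylpentyl]-1,4a-dimethyl-6-methylidenedecahydronaphthalen-1-yl]methanol | C=C1CC[C@@H]2[C@@](C)(CO)CCC[C@@]2(C)[C@@H]1CC[C@H](C)CCO[Si](C)(C)C(C)(C)C | intermediate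
28 | (2E)-3-[4-(acetyloxy)phenyl]prop-2-enoic acid | CC(=O)Oc1ccc(/C=C/C(=O)O)cc1 | starting material
29 | (2E)-3-[4-(acetyloxy)phenyl]prop-2-enoyl chloride | CC(=O)Oc1ccc(/C=C/C(Cl)=O)cc1 | intermediate
30 | [(1S,4aS,5R,8aS)-5-[(3S)-5-{[tert-butyl(dimethyl)silyl]oxy}-3-methylpentyl]-1,4a-dimethyl-6-methylidenedecahydronaphthalen-1-yl]methyl (2E)-3-[4-(acetyloxy)phenyl]prop-2-enoate | C=C1CC[C@@H]2[C@@](C)(COC(=O)/C=C/c3ccc(OC(C)=O)cc3)CCC[C@@]2(C)[C@@H]1CC[C@H](C)CCO[Si](C)(C)C(C)(C)C | intermediate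
31 | [(1S,4aS,5R,8aS)-5-[(3S)-5-hydroxy-3-methylpentyl]-1,4a-dimethyl-6-methylidenedecahydronaphthalen-1-yl]methyl (2E)-3-[4-(acetyloxy)phenyl]prop-2-enoate | C=C1CC[C@@H]2[C@@](C)(COC(=O)/C=C/c3ccc(OC(C)=O)cc3)CCC[C@@]2(C)[C@@H]1CC[C@H](C)CCO | intermediate
32 | (3S)-5-[(1R,4aS,5S,8aS)-5-({[(2E)-3-(4-acetyloxyphenyl)prop-2-enoyl]oxy}methyl)-5,8a-dimethyl-2-methylidenedecahydronaphthalen-1-yl]-3-methylpentanoic acid | C=C1CC[C@@H]2[C@@](C)(COC(=O)/C=C/c3ccc(OC(C)=O)cc3)CCC[C@@]2(C)[C@@H]1CC[C@H](C)CC(=O)O | intermediate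
33 | (3S)-5-[(1R,4aS,5S,8aS)-5-({[(2E)-3-(4-hydroxyphenyl)prop-2-enoyl]oxy}methyl)-5,8a-dimethyl-2-methylidenedecahydronaphthalen-1-yl]-3-methylpentanoic acid | C=C1CC[C@@H]2[C@@](C)(COC(=O)/C=C/c3ccc(O)cc3)CCC[C@@]2(C)[C@@H]1CC[C@H](C)CC(=O)O | target

Total step count: 14. Longest linear sequence: 11 steps (steps 1–5 and 9–14); steps 6–8 make the side-chain iodide.

Steps most likely to fail

Step 5. C-alkylation of the hindered, fully substituted enolate carbon C10 by an unactivated primary iodide may be slow, so that O-alkylation and proton transfer to the ester site erode the required order of the two bond formations. The fallback brings the trimethylene unit in stepwise and sets out from 11. LiN(i-Pr)2 and allyl bromide, a far better electrophile for quaternary-centre formation, should give the trans allyl ketone F1. Hydroboration with 9-BBN and NaBO3 oxidation should give the primary alcohol F2, and I2/PPh3/imidazole the iodide F3. KN(SiMe3)2 in THF then closes ring A through the ester enolate, and the route is rejoined at 14.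

Step 9. The organometallic may fail to add to the C9 carbonyl, which is flanked by the quaternary C10 and deactivated as a vinylogous ester, and may attack the C18 ester instead. The fallback sets out from 14 and puts the side chain on by cross-coupling. Aqueous HCl should hydrolyse the enol ether to the hydroxymethylene ketone F4, and aqueous NaOH should remove the formyl group (retro-Claisen) to give the ketone F5. LiN(i-Pr)2 and PhNTf2 give the enol triflate F6, since only C8 carries α-hydrogens. Negishi coupling with the alkylzinc iodide F7 (from 19 and zinc dust) under PdCl2(dppf) should give the alkene F8. BH3·THF then NaOH/H2O2 adds hydrogen to C9 and oxygen to C8 from the face opposite the C10 methyl, giving the alcohol F9. Dess–Martin periodinane gives the 8-ketone F10, in which C9 can equilibrate to the equatorial side chain. Wittig methylenation with Ph3P=CH2 gives the exocyclic alkene ester F11, and LiAlH4 reduces the ester, so the route is rejoined at 27.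

Step 11. Hydrogen transfer from the diazene to C9 may show poor facial selectivity, or the Mitsunobu substitution beside the tetrasubstituted alkene may be sluggish. The fallback sets out from 23 and uses palladium-catalysed allylic formate hydrogenolysis. Formic acetic anhydride and pyridine should give the bis-formate F12. Pd(OAc)2 and n-Bu3P in hot dioxane should ionise only the allylic formate and transfer hydride from palladium to the more substituted allyl terminus C9 on the face opposite the C10 methyl, with loss of CO2, to give the exocyclic alkene formate F13. K2CO3 in MeOH removes the C18 formate, and the route is rejoined at 27.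

Further compounds
F1 | step 5 | ethyl 2-[(1R,2R,4E)-2-methyl-3-oxo-2-(prop-2-en-1-yl)-4-[(propan-2-yloxy)methylidene]cyclohexyl]propanoate | CC(C)O/C=C1\CC[C@H](C(C)C(=O)OCC)[C@@](C)(CC=C)C1=O
F2 | step 5 | ethyl 2-[(1R,2R,4E)-2-(3-hydroxypropyl)-2-methyl-3-oxo-4-[(propan-2-yloxy)methylidene]cyclohexyl]propanoate | CC(C)O/C=C1\CC[C@H](C(C)C(=O)OCC)[C@@](C)(CCCO)C1=O
F3 | step 5 | ethyl 2-[(1R,2R,4E)-2-(3-iodopropyl)-2-methyl-3-oxo-4-[(propan-2-yloxy)methylidene]cyclohexyl]propanoate | CC(C)O/C=C1\CC[C@H](C(C)C(=O)OCC)[C@@](C)(CCCI)C1=O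
F4 | step 9 | ethyl (1S,4aR,8aS)-6-(hydroxymethylidene)-1,4a-dimethyl-5-oxodecahydronaphthalene-1-carboxylate | OC=C1CC[C@@H]2[C@@](C)(C(=O)OCC)CCC[C@@]2(C)C1=O
F5 | step 9 | ethyl (1S,4aR,8aS)-1,4a-dimethyl-5-oxodecahydronaphthalene-1-carboxylate | C1CC[C@@H]2[C@@](C)(C(=O)OCC)CCC[C@@]2(C)C1=O
F6 | step 9 | ethyl (1S,4aR,8aS)-1,4a-dimethyl-5-{[(trifluoromethyl)sulfonyl]oxy}-1,2,3,4,4a,7,8,8a-octahydronaphthalene-1-carboxylate | C=1CC[C@@H]2[C@@](C)(C(=O)OCC)CCC[C@@]2(C)C1OS(=O)(=O)C(F)(F)F
F7 | step 9 | [(3R)-5-{[tert-butyl(dimethyl)silyl]oxy}-3-methylpentyl]zinc iodide | I[Zn]CC[C@H](C)CCO[Si](C)(C)C(C)(C)C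
F8 | step 9 | ethyl (1S,4aR,8aS)-5-[(3S)-5-{[tert-butyl(dimethyl)silyl]oxy}-3-methylpentyl]-1,4a-dimethyl-1,2,3,4,4a,7,8,8a-octahydronaphthalene-1-carboxylate | C=1CC[C@@H]2[C@@](C)(C(=O)OCC)CCC[C@@]2(C)C1CC[C@H](C)CCO[Si](C)(C)C(C)(C)C
F9 | step 9 | 8-hydroxy ethyl ester (labdane numbering; H on C9 anti to the C10 methyl, C8 not defined) | OC1CC[C@@H]2[C@@](C)(C(=O)OCC)CCC[C@@]2(C)[C@@H]1CC[C@H](C)CCO[Si](C)(C)C(C)(C)C
F10 | step 9 | 8-oxo ethyl ester (labdane numbering; side chain on C9 equatorial) | O=C1CC[C@@H]2[C@@](C)(C(=O)OCC)CCC[C@@]2(C)[C@@H]1CC[C@H](C)CCO[Si](C)(C)C(C)(C)C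
F11 | step 9 | ethyl (1S,4aS,5R,8aS)-5-[(3S)-5-{[tert-butyl(dimethyl)silyl]oxy}-3-methylpentyl]-1,4a-dimethyl-6-methylidenedecahydronaphthalene-1-carboxylate | C=C1CC[C@@H]2[C@@](C)(C(=O)OCC)CCC[C@@]2(C)[C@@H]1CC[C@H](C)CCO[Si](C)(C)C(C)(C)C
F12 | step 11 | bis-formate of diol 23 | O=COCC=1CC[C@@H]2[C@@](C)(COC=O)CCC[C@@]2(C)C1CC[C@H](C)CCO[Si](C)(C)C(C)(C)C
F13 | step 11 | C18 formate of alcohol 27 | C=C1CC[C@@H]2[C@@](C)(COC=O)CCC[C@@]2(C)[C@@H]1CC[C@H](C)CCO[Si](C)(C)C(C)(C)C
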